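**Retrosynthetic overview**

- The last step is acidolysis of four tert-butyl esters and one triethylsilyl ether from the protected lactone 27.
- The strategy rests on the γ-butyrolactone ring (O1, C2 carbonyl, C3, C4, C5). C2–C3–C4 is a homoenolate and O1–C5 is the carbonyl of a C15 trienal, so cutting C4–C5 and O1–C2 gives the β-iodo ester 17 and trienal 23. The lactone is the only ring and it closes in the same step.
- Iodide 17 comes from dimethyl (R)-malate: anti benzyloxymethylation sets C3, dioxolanone alkylation with retention sets Cq, the Cq acid is esterified with the isocitrate alcohol 4 (from L-malic acid), and the benzyl ether is turned into the iodide last.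
- Trienal 23 comes from pent-4-yn-1-ol and 1-bromooct-2-yne: skipped diyne, Z,Z-diene, aldehyde, E-enal.

Key step: step 17

Remark: Cq is the carbinol carbon on C3; the (1R,2R)-bis(triflamide) ligand is assumed to deliver the alkyl group to the Si face of 23 as it does with benzaldehyde and simple enals, and its enantiomer would be used if the opposite sense were found.

**Route**

Step 1
Reactants: 1 L-malic acid
Product: 2 di-tert-butyl (S)-malate
Conditions: O-tert-butyl-N,N'-diisopropylisourea (2.5 equiv), CH2Cl2/THF, rt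
Reagents that add atoms: O-tert-butyl-N,N'-diisopropylisourea, CC(C)N=C(OC(C)(C)C)NC(C)C
Why: Isourea esterification, in which each carboxylic acid protonates the isourea and is tert-butylated while the secondary alcohol, which needs copper catalysis to react, stays free and the stereocentre is untouched.

Step 2
Reactants: 2 di-tert-butyl (S)-malate
Product: 4 tri-tert-butyl (1S,2R)-1-hydroxypropane-1,2,3-tricarboxylate, via dilithium alkoxide enolate 3 (not isolated)
Conditions: LiN(SiMe3)2 (2.2 equiv), THF, −78 → −20 °C; BrCH2CO2tBu, −78 → −15 °C; AcOH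
Reagents that add atoms: tert-butyl bromoacetate, BrCC(=O)OC(C)(C)C
Why: Frater–Seebach alkylation, in which the chelated alkoxide enolate should be attacked anti to the carbinol substituent and so set the new centre (R), giving the (2S,3R)-isocitrate triester.

Step 3
Reactants: 5 dimethyl (R)-malate
Product: 7 dimethyl (2R,3S)-3-[(benzyloxy)methyl]malate (C2 is the carbinol carbon), via dilithium alkoxide enolate 6 (not isolated)
Conditions: LiN(SiMe3)2 (2.2 equiv), THF, −78 → −20 °C; BnOCH2Cl, −78 → −20 °C; AcOH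
Reagents that add atoms: benzyl chloromethyl ether, ClCOCc1ccccc1
Why: Frater–Seebach alkylation with a reactive alkoxymethyl chloride, where anti attack on the chelated dianion should set C3 (S) and install C4 as a benzyl-protected hydroxymethyl group.

Step 4
Reactants: 7 dimethyl (2R,3S)-3-[(benzyloxy)methyl]malate
Product: 8 (2R,3S)-3-[(benzyloxy)methyl]malic acid
Conditions: LiOH (3 equiv), THF/H2O, 0 °C → rt; then 1 M HCl to pH 2
Reagents that add atoms: lithium hydroxide, [Li+].[OH-]
Why: Ester saponification, in which each carboxylate formed shuts down enolisation at C3 so that neither epimerisation nor loss of benzyl alcohol should compete.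

Step 5
Reactants: 8 (2R,3S)-3-[(benzyloxy)methyl]malic acid
Product: 9 (2S)-3-(benzyloxy)-2-[(2R,4R)-2-tert-butyl-5-oxo-1,3-dioxolan-4-yl]propanoic acid (cis-dioxolanone)
Conditions: tBuCHO, TsOH·H2O (cat.), H2SO4 (cat.), pentane, reflux, Dean–Stark
Reagents that add atoms: pivalaldehyde, CC(C)(C)C=O
Why: Acid-catalysed acetalisation of the α-hydroxy acid (Seebach dioxolanone), where the five-membered ring is preferred over the six-membered dioxanone and equilibration should place the tert-butyl group cis to the side chain.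

Step 6
Reactants: 9 cis-dioxolanone acid
Product: 11 (2S)-3-(benzyloxy)-2-[(2R,4R)-4-(2-tert-butoxy-2-oxoethyl)-2-tert-butyl-5-oxo-1,3-dioxolan-4-yl]propanoic acid, via dilithium carboxylate enolate 10 (not isolated)
Conditions: LiN(SiMe3)2 (2.2 equiv), THF, −78 °C; BrCH2CO2tBu, −78 → −20 °C; cold 1 M HCl
Reagents that add atoms: tert-butyl bromoacetate, BrCC(=O)OC(C)(C)C
Why: Seebach self-regeneration of stereocentres, in which the carboxylate protects the C3 hydrogen, the ring enolate is alkylated on the face opposite the tert-butyl group, and the new arm therefore takes the place of hydrogen with retention to set Cq (R).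

Step 7
Reactants: 11 quaternised dioxolanone acid
Product: 12 methyl (2S)-3-(benzyloxy)-2-[(2R,4R)-4-(2-tert-butoxy-2-oxoethyl)-2-tert-butyl-5-oxo-1,3-dioxolan-4-yl]propanoate
Conditions: Me3SiCHN2, toluene/MeOH (4:1), 0 °C
Reagents that add atoms: (trimethylsilyl)diazomethane, C[Si](C)(C)C=[N+]=[N-]
Why: Diazoalkane O-methylation, which is specific for the free acid under neutral conditions and leaves the dioxolanone, the tert-butyl ester and both stereocentres alone.

Step 8
Reactants: 12 dioxolanone methyl ester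
Product: 13 (2R)-2-[(2S)-3-(benzyloxy)-1-methoxy-1-oxopropan-2-yl]-4-tert-butoxy-2-hydroxy-4-oxobutanoic acid
Conditions: LiOH (1.1 equiv), THF/H2O (3:1), 0 °C; then 1 M HCl to pH 3
Reagents that add atoms: lithium hydroxide, [Li+].[OH-]
Why: Selective saponification, in which the acylal-type dioxolanone carbonyl is far more electrophilic than the methyl and tert-butyl esters, so one equivalent of hydroxide should open it and the hemiacetal then sheds pivalaldehyde to free the Cq acid and the tertiary alcohol.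

Step 9
Reactants: 13 Cq hydroxy acid; 4 tri-tert-butyl (1S,2R)-1-hydroxypropane-1,2,3-tricarboxylate
Product: 14 tri-tert-butyl (1S,2R)-1-{[(2R)-2-[(2S)-3-(benzyloxy)-1-methoxy-1-oxopropan-2-yl]-4-tert-butoxy-2-hydroxy-4-oxobutanoyl]oxy}propane-1,2,3-tricarboxylate
Conditions: 2-methyl-6-nitrobenzoic anhydride (1.3 equiv), DMAP (0.3 equiv), Et3N (3 equiv), CH2Cl2, rt
Reagents that add atoms: none
Why: Shiina esterification through the mixed anhydride and acylpyridinium, suited to hindered partners, where the activated carbon is quaternary and cannot epimerise and the tertiary alcohol is too hindered to be acylated.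

Step 10
Reactants: 14 isocitrate ester with free tertiary alcohol
Product: 15 tri-tert-butyl (1S,2R)-1-{[(2R)-2-[(2S)-3-(benzyloxy)-1-methoxy-1-oxopropan-2-yl]-4-tert-butoxy-4-oxo-2-[(triethylsilyl)oxy]butanoyl]oxy}propane-1,2,3-tricarboxylate
Conditions: Et3SiOTf, 2,6-lutidine, CH2Cl2, 0 °C → rt
Reagents that add atoms: triethylsilyl trifluoromethanesulfonate, CC[Si](CC)(CC)OS(=O)(=O)C(F)(F)F
Why: Silyl triflate silylation, which is strong enough for a hindered tertiary alcohol while the non-nucleophilic base leaves the esters and the C3 hydrogen untouched, removing the only acidic proton before the organozinc is made.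

Step 11
Reactants: 15 benzyl ether
Product: 16 tri-tert-butyl (1S,2R)-1-{[(2R)-4-tert-butoxy-2-[(2S)-3-hydroxy-1-methoxy-1-oxopropan-2-yl]-4-oxo-2-[(triethylsilyl)oxy]butanoyl]oxy}propane-1,2,3-tricarboxylate
Conditions: H2 (1 atm), Pd/C (10% Pd), EtOAc, rt
Reagents that add atoms: none
Why: Hydrogenolysis of the benzyl ether under neutral, non-alcoholic conditions, which should keep the silyl ether and esters intact and give no catalyst for lactonisation of the freed C4 alcohol, which is taken on at once.

Step 12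
Reactants: 16 primary alcohol
Product: 17 tri-tert-butyl (1S,2R)-1-{[(2R)-4-tert-butoxy-2-[(2S)-3-iodo-1-methoxy-1-oxopropan-2-yl]-4-oxo-2-[(triethylsilyl)oxy]butanoyl]oxy}propane-1,2,3-tricarboxylate
Conditions: I2, PPh3, imidazole, CH2Cl2, 0 °C, dark
Reagents that add atoms: iodine, II
Why: Appel-type iodination, in which iodide displaces the alkoxyphosphonium at the primary carbon C4 under conditions mild enough to leave the adjacent C3 centre alone, as in the standard preparation of β-iodo esters from β-hydroxy esters.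

Step 13
Reactants: 18 pent-4-yn-1-ol; 19 1-bromooct-2-yne
Product: 20 trideca-4,7-diyn-1-ol
Conditions: CuI (1.0 equiv), Cs2CO3 (1.0 equiv), DMF, rt
Reagents that add atoms: none
Why: Copper-mediated coupling of a terminal alkyne with a propargylic bromide, in which the copper acetylide should displace bromide without allene formation and tolerate the free alcohol, giving the skipped diyne.

Step 14
Reactants: 20 trideca-4,7-diyn-1-ol
Product: 21 (4Z,7Z)-trideca-4,7-dien-1-ol
Conditions: H2 (1 atm), Ni(OAc)2·4H2O, NaBH4, ethylenediamine, EtOH, rt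
Reagents that add atoms: none
Why: Semihydrogenation over P-2 nickel boride, where syn delivery of hydrogen to each alkyne gives both Z alkenes and the diamine-poisoned catalyst should stop at the diene.

Step 15
Reactants: 21 (4Z,7Z)-trideca-4,7-dien-1-ol
Product: 22 (4Z,7Z)-trideca-4,7-dienal
Conditions: TEMPO (10 mol%), PhI(OAc)2 (1.1 equiv), CH2Cl2, rt
Reagents that add atoms: none
Why: Oxoammonium (TEMPO) oxidation, which stops at the aldehyde and does not touch or isomerise the skipped Z,Z-diene.

Step 16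
Reactants: 22 (4Z,7Z)-trideca-4,7-dienal
Product: 23 (2E,6Z,9Z)-pentadeca-2,6,9-trienal
Conditions: Ph3P=CHCHO (1.1 equiv), toluene, 70 °C
Reagents that add atoms: (triphenylphosphoranylidene)acetaldehyde, O=CC=P(c1ccccc1)(c1ccccc1)c1ccccc1
Why: Wittig reaction with a stabilised formylmethylene ylide, which should give the E-enal and react faster with the saturated aldehyde than with the conjugated product.

Step 17
Reactants: 17 head iodide; 23 (2E,6Z,9Z)-pentadeca-2,6,9-trienal
Product: 27 tri-tert-butyl (1S,2R)-1-{[(2R)-4-tert-butoxy-4-oxo-2-[(3S,5S)-2-oxo-5-[(1E,5Z,8Z)-tetradeca-1,5,8-trien-1-yl]oxolan-3-yl]-2-[(triethylsilyl)oxy]butanoyl]oxy}propane-1,2,3-tricarboxylate, via bis-alkylzinc 24 (not isolated), via alkyl(trimethylsilylmethyl)zinc 25 (not isolated), via C5 hydroxy methyl ester 26 (not isolated)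
Conditions: ZnEt2 (5 equiv), CuI (0.3 mol%), neat, 50 °C, then 0.1 mmHg; Zn(CH2SiMe3)2 (0.5 equiv), toluene; Ti(OiPr)4 (2 equiv), (1R,2R)-1,2-bis(trifluoromethanesulfonamido)cyclohexane (8 mol%), 23, toluene, −20 °C; aq. NH4Cl; PPTS (cat.), CH2Cl2, rt
Reagents that add atoms: none
Why: Copper-initiated iodine–zinc exchange turns the primary iodide into dialkylzinc 24, a zinc homoenolate chelated by the C2 ester and inert toward its own esters, and redistribution with Zn(CH2SiMe3)2 gives mixed reagent 25 in which the silylmethyl group is a non-transferable ligand. The chiral titanium bis(sulfonamide) complex activates the enal carbonyl and transfers C4 to it in the 1,2 sense, which is the known titanium bis(sulfonamide)-catalysed enantioselective addition of functionalised dialkylzincs to enals. The only ring, lactone O1–C2–C3–C4–C5, closes by 5-exo-trig acyl substitution of the C5 alkoxide on the C2 methyl ester with loss of methanol, finished by catalytic PPTS if hydroxy ester 26 persists. C5 is set by the catalyst, the (1R,2R)-ligand being expected to direct the alkyl group to the Si face and give (S)-C5, while C3 comes in from 17 and is not enolised under these neutral conditions, so the ring should form 3,5-trans. The step needs 1,2- over 1,4-addition (secured by oxophilic titanium activation), reagent control of the enal face (C3 sits two bonds from the forming bond), and closure on C2, not on the Cq ester or a tert-butyl ester (secured by the five-membered transition state and the unhindered methyl ester).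

Step 18
Reactants: 27 protected lactone
Product: 28 (1S,2R)-1-{[(2R)-3-carboxy-2-hydroxy-2-[(3S,5S)-2-oxo-5-[(1E,5Z,8Z)-tetradeca-1,5,8-trien-1-yl]oxolan-3-yl]propanoyl]oxy}propane-1,2,3-tricarboxylic acid (CNP0327249.2)
Conditions: CF3CO2H/CH2Cl2 (1:2), H2O (5 equiv), 0 °C → rt
Reagents that add atoms: none
Why: Acidolysis, in which the four tert-butyl esters should leave as isobutene and the tertiary silyl ether should be solvolysed, while the lactone, the isocitrate ester linkage and the alkenes are expected to survive short exposure at low temperature.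

**Compound list**

1 | L-malic acid | O[C@@H](CC(=O)O)C(=O)O | starting material
2 | di-tert-butyl (S)-malate | O[C@@H](CC(=O)OC(C)(C)C)C(=O)OC(C)(C)C | intermediate
3 | dilithium alkoxide enolate of 2 | [Li]O[C@@H](C=C(O[Li])OC(C)(C)C)C(=O)OC(C)(C)C | intermediate
4 | tri-tert-butyl (1S,2R)-1-hydroxypropane-1,2,3-tricarboxylate (isocitrate alcohol) | O[C@H](C(=O)OC(C)(C)C)[C@@H](CC(=O)OC(C)(C)C)C(=O)OC(C)(C)C | intermediate
5 | dimethyl (R)-malate | COC(=O)[C@H](O)CC(=O)OC | starting material
6 | dilithium alkoxide enolate of 5 | COC(=O)[C@H](O[Li])C=C(O[Li])OC | intermediate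
7 | dimethyl (2R,3S)-3-[(benzyloxy)methyl]malate | COC(=O)[C@H](O)[C@H](COCc1ccccc1)C(=O)OC | intermediate
8 | (2R,3S)-3-[(benzyloxy)methyl]malic acid | OC(=O)[C@H](O)[C@H](COCc1ccccc1)C(=O)O | intermediate
9 | (2S)-3-(benzyloxy)-2-[(2R,4R)-2-tert-butyl-5-oxo-1,3-dioxolan-4-yl]propanoic acid | OC(=O)[C@@H](COCc1ccccc1)[C@H]1O[C@@H](C(C)(C)C)OC1=O | intermediate
10 | dilithium carboxylate enolate of 9 | [Li]OC(=O)[C@@H](COCc1ccccc1)C1=C(O[Li])O[C@H](C(C)(C)C)O1 | intermediate
11 | (2S)-3-(benzyloxy)-2-[(2R,4R)-4-(2-tert-butoxy-2-oxoethyl)-2-tert-butyl-5-oxo-1,3-dioxolan-4-yl]propanoic acid | OC(=O)[C@@H](COCc1ccccc1)[C@@]1(CC(=O)OC(C)(C)C)O[C@@H](C(C)(C)C)OC1=O | intermediate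
12 | methyl ester of 11 | COC(=O)[C@@H](COCc1ccccc1)[C@@]1(CC(=O)OC(C)(C)C)O[C@@H](C(C)(C)C)OC1=O | intermediate
13 | (2R)-2-[(2S)-3-(benzyloxy)-1-methoxy-1-oxopropan-2-yl]-4-tert-butoxy-2-hydroxy-4-oxobutanoic acid | COC(=O)[C@@H](COCc1ccccc1)[C@](O)(CC(=O)OC(C)(C)C)C(=O)O | intermediate
14 | isocitrate ester of 13 (free tertiary alcohol, benzyl ether) | COC(=O)[C@@H](COCc1ccccc1)[C@](O)(CC(=O)OC(C)(C)C)C(=O)O[C@H](C(=O)OC(C)(C)C)[C@@H](CC(=O)OC(C)(C)C)C(=O)OC(C)(C)C | intermediate
15 | triethylsilyl ether of 14 | COC(=O)[C@@H](COCc1ccccc1)[C@](O[Si](CC)(CC)CC)(CC(=O)OC(C)(C)C)C(=O)O[C@H](C(=O)OC(C)(C)C)[C@@H](CC(=O)OC(C)(C)C)C(=O)OC(C)(C)C | intermediate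
16 | C4 primary alcohol (debenzylated 15) | COC(=O)[C@@H](CO)[C@](O[Si](CC)(CC)CC)(CC(=O)OC(C)(C)C)C(=O)O[C@H](C(=O)OC(C)(C)C)[C@@H](CC(=O)OC(C)(C)C)C(=O)OC(C)(C)C | intermediate
17 | head iodide (C4 iodide, C2 methyl ester, Cq triethylsilyl ether, tri-tert-butyl isocitrate ester) | COC(=O)[C@@H](CI)[C@](O[Si](CC)(CC)CC)(CC(=O)OC(C)(C)C)C(=O)O[C@H](C(=O)OC(C)(C)C)[C@@H](CC(=O)OC(C)(C)C)C(=O)OC(C)(C)C | intermediate
18 | pent-4-yn-1-ol | C#CCCCO | starting material
19 | 1-bromooct-2-yne | CCCCCC#CCBr | starting material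
20 | trideca-4,7-diyn-1-ol | CCCCCC#CCC#CCCCO | intermediate
21 | (4Z,7Z)-trideca-4,7-dien-1-ol | CCCCC/C=C\C/C=C\CCCO | intermediate
22 | (4Z,7Z)-trideca-4,7-dienal | CCCCC/C=C\C/C=C\CCC=O | intermediate
23 | (2E,6Z,9Z)-pentadeca-2,6,9-trienal | CCCCC/C=C\C/C=C\CC/C=C/C=O | intermediate
24 | bis-alkylzinc from 17 (zinc on C4 of two head units) | [Zn](C[C@@H]([C@](O[Si](CC)(CC)CC)(CC(=O)OC(C)(C)C)C(=O)O[C@H](C(=O)OC(C)(C)C)[C@@H](CC(=O)OC(C)(C)C)C(=O)OC(C)(C)C)C(=O)OC)C[C@@H]([C@](O[Si](CC)(CC)CC)(CC(=O)OC(C)(C)C)C(=O)O[C@H](C(=O)OC(C)(C)C)[C@@H](CC(=O)OC(C)(C)C)C(=O)OC(C)(C)C)C(=O)OC | intermediate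
25 | alkyl(trimethylsilylmethyl)zinc from 24 | C[Si](C)(C)C[Zn]C[C@@H]([C@](O[Si](CC)(CC)CC)(CC(=O)OC(C)(C)C)C(=O)O[C@H](C(=O)OC(C)(C)C)[C@@H](CC(=O)OC(C)(C)C)C(=O)OC(C)(C)C)C(=O)OC | intermediate
26 | (5S)-C5 hydroxy C2 methyl ester (open form of 27) | CCCCC/C=C\C/C=C\CC/C=C/[C@@H](O)C[C@@H]([C@](O[Si](CC)(CC)CC)(CC(=O)OC(C)(C)C)C(=O)O[C@H](C(=O)OC(C)(C)C)[C@@H](CC(=O)OC(C)(C)C)C(=O)OC(C)(C)C)C(=O)OC | intermediate
27 | protected 3,5-trans lactone (Cq triethylsilyl ether, four tert-butyl esters) | CCCCC/C=C\C/C=C\CC/C=C/[C@@H]1C[C@@H]([C@](O[Si](CC)(CC)CC)(CC(=O)OC(C)(C)C)C(=O)O[C@H](C(=O)OC(C)(C)C)[C@@H](CC(=O)OC(C)(C)C)C(=O)OC(C)(C)C)C(=O)O1 | intermediate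
28 | CNP0327249.2 | CCCCC/C=C\C/C=C\CC/C=C/[C@@H]1C[C@@H]([C@](O)(CC(=O)O)C(=O)O[C@H](C(=O)O)[C@@H](CC(=O)O)C(=O)O)C(=O)O1 | target

**Step count and risks**

Total step count: 18. Longest linear sequence: 12 steps (steps 3–12, 17 and 18, from dimethyl (R)-malate).

Steps most likely to fail:

1. Step 17. The iodine–zinc exchange may stall or the C4 radical may fragment on so heavily functionalised a substrate. The chelated β-zincio ester may transfer too slowly, facial selectivity at the enal may be low, or the alkoxide may close on the wrong ester. The fallback sets out from 17 and 23 and comes back at 26. Trienal 23 would be oxidised (NaClO2, NaH2PO4, 2-methylbut-2-ene, tBuOH/H2O) to (2E,6Z,9Z)-pentadeca-2,6,9-trienoic acid F1 and converted with oxalyl chloride and catalytic DMF into (2E,6Z,9Z)-pentadeca-2,6,9-trienoyl chloride F2. Iodide 17 would be inserted with activated zinc dust and LiCl in THF to give the alkylzinc iodide F3, which would be acylated by F2 under Pd(PPh3)4 catalysis, as is done with serine-derived β-zincio esters, to the C5 ketone (enone) F4. Corey–Bakshi–Shibata reduction of F4 with (R)-2-methyl-CBS-oxazaborolidine and catecholborane in toluene at −78 °C, the alkenyl group acting as the large substituent, should set (S)-C5 and give 26, which lactonises to 27 as in step 17.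

2. Step 9. Acyl transfer from a carbonyl on a quaternary carbon to a hindered, weakly nucleophilic α-hydroxy ester may be too slow, so the mixed anhydride could decompose or be diverted. The fallback sets out from 4 and 13 and comes back at 14, and it forms the ester bond at the alcohol carbon instead. Alcohol 4 would be inverted by a Mitsunobu reaction with 4-nitrobenzoic acid (PPh3, DIAD, THF) to tri-tert-butyl (1R,2R)-1-[(4-nitrobenzoyl)oxy]propane-1,2,3-tricarboxylate F5. Brief methanolysis (K2CO3 cat., MeOH, 0 °C) would give tri-tert-butyl (1R,2R)-1-hydroxypropane-1,2,3-tricarboxylate F6. A second Mitsunobu reaction of acid 13 with F6 (PPh3, DIAD, toluene) should then give 14 by inversion, the tertiary alcohol of 13 being inert.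

3. Step 6. The hindered dianion may deprotonate the bromoacetate instead of being alkylated, or the C3 substituent may erode conversion and face selectivity at the new quaternary centre. The fallback sets out from 9 and comes back at 12, bringing the arm in as an allyl group and unmasking it oxidatively. Dianion 10 would be alkylated with allyl bromide to (2S)-3-(benzyloxy)-2-[(2R,4R)-4-allyl-2-tert-butyl-5-oxo-1,3-dioxolan-4-yl]propanoic acid F7 and methylated with Me3SiCHN2 to its methyl ester F8. Ozonolysis (O3, CH2Cl2, −78 °C; PPh3) would give the aldehyde F9, and Pinnick oxidation (NaClO2, NaH2PO4, 2-methylbut-2-ene) the carboxymethyl acid F10. tert-Butylation with O-tert-butyl-N,N'-diisopropylisourea should then give 12.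

**Further compounds**

F1 | step 17 | (2E,6Z,9Z)-pentadeca-2,6,9-trienoic acid | CCCCC/C=C\C/C=C\CC/C=C/C(=O)O
F2 | step 17 | (2E,6Z,9Z)-pentadeca-2,6,9-trienoyl chloride | CCCCC/C=C\C/C=C\CC/C=C/C(=O)Cl
F3 | step 17 | alkylzinc iodide from 17 | I[Zn]C[C@@H]([C@](O[Si](CC)(CC)CC)(CC(=O)OC(C)(C)C)C(=O)O[C@H](C(=O)OC(C)(C)C)[C@@H](CC(=O)OC(C)(C)C)C(=O)OC(C)(C)C)C(=O)OC
F4 | step 17 | C5 ketone (enone) of the open chain | CCCCC/C=C\C/C=C\CC/C=C/C(=O)C[C@@H]([C@](O[Si](CC)(CC)CC)(CC(=O)OC(C)(C)C)C(=O)O[C@H](C(=O)OC(C)(C)C)[C@@H](CC(=O)OC(C)(C)C)C(=O)OC(C)(C)C)C(=O)OC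
F5 | step 9 | tri-tert-butyl (1R,2R)-1-[(4-nitrobenzoyl)oxy]propane-1,2,3-tricarboxylate | O=C(O[C@@H](C(=O)OC(C)(C)C)[C@@H](CC(=O)OC(C)(C)C)C(=O)OC(C)(C)C)c1ccc(cc1)[N+](=O)[O-]
F6 | step 9 | tri-tert-butyl (1R,2R)-1-hydroxypropane-1,2,3-tricarboxylate | O[C@@H](C(=O)OC(C)(C)C)[C@@H](CC(=O)OC(C)(C)C)C(=O)OC(C)(C)C
F7 | step 6 | (2S)-3-(benzyloxy)-2-[(2R,4R)-4-allyl-2-tert-butyl-5-oxo-1,3-dioxolan-4-yl]propanoic acid | OC(=O)[C@@H](COCc1ccccc1)[C@@]1(CC=C)O[C@@H](C(C)(C)C)OC1=O
F8 | step 6 | methyl ester of F7 | COC(=O)[C@@H](COCc1ccccc1)[C@@]1(CC=C)O[C@@H](C(C)(C)C)OC1=O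
F9 | step 6 | aldehyde from ozonolysis of F8 | COC(=O)[C@@H](COCc1ccccc1)[C@@]1(CC=O)O[C@@H](C(C)(C)C)OC1=O
F10 | step 6 | carboxymethyl acid from F9 | COC(=O)[C@@H](COCc1ccccc1)[C@@]1(CC(=O)O)O[C@@H](C(C)(C)C)OC1=O
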